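**Strategy.** Everything rests on disconnecting the O–C10 bond of the bridging 3(2H)-furanone (ring atoms O, C3, C2, C1, C10) that spans the ten-membered carbocycle. In one operation the C3 enone oxygen opens a 1,10-epoxide at the tertiary C10: the five-membered oxacycle closes, quaternary C10 is set by inversion, and C1 keeps the oxygen later needed as the ketone. The precursor is the 15-O-TBS (1S,10S)-1,10-epoxy-3-oxo-heliangolide 8-methacrylate. Because inversion demands the (1S,10S) epoxide, which peripheral epoxidation of the closed ring is not expected to give, the epoxide is set by a chiral dioxirane on the open chain, before Nozaki–Hiyama–Kishi closure.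

Key step: step 16

Remarks and assumptions on the chemistry:
- Precursor 26 and product 27 are used as drawn: anti opening of the (1S,10S)-epoxide gives (10R) with the C1 hydroxyl syn to C14, and C1 stays (S).
- Silyl ethers 1 and 10 are bought as catalogue compounds (each is otherwise one silylation from the parent alkynol).
- (R,R)-ProPhenol is assumed to deliver the (S)-carbinol 12; if the sense is opposite, the (S,S)-ligand is used.
- The open-chain olefin is assumed to follow the usual Shi sense, so the (1S,10S)-epoxide calls for the L-fructose-derived ketone (ent-Shi ketone, made from L-sorbose).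
- Germacrane numbering (C1–C15) is used for all intermediates.

**Route**

Step 1
Reactants: 1 tert-butyl(but-3-yn-1-yloxy)dimethylsilane; 2 ethylene oxide
Product: 5 (E)-6-(tert-butyldimethylsilyloxy)-4-methylhex-3-en-1-ol, via alkenyldimethylalane 3 (not isolated), via lithium alkenylalanate 4 (not isolated)
Conditions: Me3Al, Cp2ZrCl2 (0.25 equiv), CH2Cl2, 0 °C → rt; volatiles removed; n-BuLi, hexane/THF, −78 → 0 °C; ethylene oxide, THF, −30 °C → rt
Reagents that add atoms: trimethylaluminium, C[Al](C)C
Why: Zirconium-catalysed Negishi carboalumination adds methyl and aluminium syn across the terminal alkyne with aluminium at the terminus, and the derived butyl ate complex opens ethylene oxide with retention at the alkenyl carbon, so the E-trisubstituted olefin (C1=C10 with C14) is fixed here.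

Step 2
Reactants: 5 (E)-6-(tert-butyldimethylsilyloxy)-4-methylhex-3-en-1-ol
Product: 6 (E)-1-(tert-butyldimethylsilyloxy)-6-(4-methoxybenzyloxy)-3-methylhex-3-ene
Conditions: NaH, PMBCl, Bu4NI (cat.), THF/DMF, 0 °C → rt
Reagents that add atoms: 4-methoxybenzyl chloride, COc1ccc(CCl)cc1
Why: Williamson etherification of the primary sodium alkoxide; the silyl ether tolerates sodium hydride.

Step 3
Reactants: 6 (E)-1-(tert-butyldimethylsilyloxy)-6-(4-methoxybenzyloxy)-3-methylhex-3-ene
Product: 7 (E)-6-(4-methoxybenzyloxy)-3-methylhex-3-en-1-ol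
Conditions: TBAF, THF, 0 °C → rt
Reagents that add atoms: none
Why: Fluoride-induced cleavage of the primary silyl ether leaves the benzyl-type ether untouched.

Step 4
Reactants: 7 (E)-6-(4-methoxybenzyloxy)-3-methylhex-3-en-1-ol
Product: 8 (E)-6-(4-methoxybenzyloxy)-3-methylhex-3-enal
Conditions: Dess–Martin periodinane, NaHCO3, CH2Cl2, 0 °C; used crude
Reagents that add atoms: none
Why: Dess–Martin oxidation under buffered, amine-free conditions gives the β,γ-unsaturated aldehyde without shifting the olefin into conjugation, provided it is used at once.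

Step 5
Reactants: 9 (E)-crotonaldehyde; 10 tert-butyldimethyl(prop-2-yn-1-yloxy)silane
Product: 12 (2E,4S)-7-(tert-butyldimethylsilyloxy)hept-2-en-5-yn-4-ol, via alkynyl(methyl)zinc 11 (not isolated)
Conditions: (R,R)-ProPhenol (20 mol%), Ph3P=O (40 mol%), Me2Zn, toluene, 0 → 4 °C
Reagents that add atoms: none
Why: Zinc–ProPhenol-catalysed asymmetric alkyne addition to an enal: the dinuclear zinc complex binds the aldehyde and the alkynylzinc and delivers the alkyne to one carbonyl face, which sets the C6 carbinol centre.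

Step 6
Reactants: 12 (2E,4S)-7-(tert-butyldimethylsilyloxy)hept-2-en-5-yn-4-ol
Product: 14 (2Z,4S,5E)-1-(tert-butyldimethylsilyloxy)-2-iodohepta-2,5-dien-4-ol, via cyclic sodium alkenylaluminate 13 (not isolated)
Conditions: Red-Al, THF, 0 °C → rt; EtOAc; then I2, THF, −78 → 0 °C; Rochelle salt work-up
Reagents that add atoms: iodine, II
Why: Hydroxyl-directed trans-hydroalumination of the propargylic alcohol puts hydride on the proximal and aluminium on the distal alkyne carbon, and iodinolysis with retention gives the Z-iodoalkene (iodine cis to C6); the isolated propenyl group and the silyl ether do not react and C6 is untouched.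

Step 7
Reactants: 14 (2Z,4S,5E)-1-(tert-butyldimethylsilyloxy)-2-iodohepta-2,5-dien-4-ol; 15 2-(bromomethyl)acrylic acid
Product: 16 (2Z,4S,5E)-1-(tert-butyldimethylsilyloxy)-2-iodohepta-2,5-dien-4-yl 2-(bromomethyl)acrylate
Conditions: N,N'-diisopropylcarbodiimide, DMAP (5 mol%), CH2Cl2, 0 °C
Reagents that add atoms: none
Why: Steglich-type carbodiimide esterification of the secondary alcohol under near-neutral conditions, with only catalytic DMAP at 0 °C so that the allylic bromide survives.

Step 8
Reactants: 16 (2Z,4S,5E)-1-(tert-butyldimethylsilyloxy)-2-iodohepta-2,5-dien-4-yl 2-(bromomethyl)acrylate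
Product: 17 (S)-3-(bromomethyl)-5-[(Z)-3-(tert-butyldimethylsilyloxy)-2-iodoprop-1-enyl]furan-2(5H)-one
Conditions: Grubbs II (5 mol%), CH2Cl2, 40 °C
Reagents that add atoms: none
Why: Ring-closing metathesis between the propenyl group and the 1,1-disubstituted acrylate olefin forms the five-membered butenolide with loss of propene; the trisubstituted iodoalkene is inert to the ruthenium carbene and C6 is not affected.

Step 9
Reactants: 8 (E)-6-(4-methoxybenzyloxy)-3-methylhex-3-enal; 17 (S)-3-(bromomethyl)-5-[(Z)-3-(tert-butyldimethylsilyloxy)-2-iodoprop-1-enyl]furan-2(5H)-one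
Product: 19 (4R,5S)-4-[(1S,3E)-1-hydroxy-6-(4-methoxybenzyloxy)-3-methylhex-3-enyl]-5-[(Z)-3-(tert-butyldimethylsilyloxy)-2-iodoprop-1-enyl]-3-methylenedihydrofuran-2(3H)-one, via allylzinc bromide 18 (not isolated)
Conditions: Zn dust, THF/sat. aq. NH4Cl, 0 °C → rt
Reagents that add atoms: none
Why: Zinc Barbier allylation: the allylzinc adds through its γ-carbon (C7) in a Zimmerman–Traxler chair, on the lactone face opposite the C6 alkenyl group (C7 trans to C6) and with the aldehyde chain equatorial (C8 as drawn), restoring the exocyclic methylene; the iodoalkene is inert to zinc.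

Step 10
Reactants: 19 the Barbier adduct (free C8 hydroxyl)
Product: 20 C8 methacrylate of 19
Conditions: methacrylic anhydride, Et3N, DMAP (cat.), CH2Cl2, 0 °C → rt
Reagents that add atoms: methacrylic anhydride, CC(=C)C(=O)OC(=O)C(C)=C
Why: DMAP-catalysed acylation of the secondary C8 alcohol with the anhydride.

Step 11
Reactants: 20 C8 methacrylate with the C1=C10 olefin
Product: 21 (1S,10S)-1,10-epoxide of 20
Conditions: ent-Shi ketone (30 mol%), Oxone, K2CO3, Bu4NHSO4 (cat.), MeCN/dimethoxymethane/aq. Na2B4O7–EDTA buffer (pH 10.5), 0 °C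
Reagents that add atoms: potassium peroxymonosulfate (Oxone), [K+].[O-]S(=O)(=O)OO
Why: Shi asymmetric epoxidation: the chiral dioxirane attacks the only electron-rich olefin through a spiro transition state, so C1 and C10 are set (1S,10S) by the catalyst; the enoates and the iodoalkene are too electron-poor to compete.

Step 12
Reactants: 21 (1S,10S)-epoxide with the C3 PMB ether
Product: 22 epoxy primary alcohol (C3 hydroxyl free)
Conditions: DDQ, CH2Cl2/pH 7 phosphate buffer, 0 °C
Reagents that add atoms: none
Why: Oxidative cleavage of the 4-methoxybenzyl ether with DDQ in buffered wet dichloromethane; epoxide, silyl ether and enoates are stable.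

Step 13
Reactants: 22 epoxy primary alcohol
Product: 23 β,γ-epoxy aldehyde (C3 aldehyde, C4 vinyl iodide)
Conditions: Dess–Martin periodinane, NaHCO3, CH2Cl2, 0 °C; used crude
Reagents that add atoms: none
Why: Buffered Dess–Martin oxidation gives the β,γ-epoxy aldehyde under amine-free conditions, which avoids β-elimination of the epoxide; it is carried on crude.

Step 14
Reactants: 23 β,γ-epoxy aldehyde
Product: 25 15-O-TBS (1S,10S)-1,10-epoxy-3-hydroxy-heliangolide 8-methacrylate (C3 epimers), via alkenylchromium(III) dichloride 24 (not isolated)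
Conditions: CrCl2 (8 equiv), NiCl2 (5 mol%), DMSO/THF, rt, syringe-pump addition (final 2 mM); crude product oxidised directly
Reagents that add atoms: none
Why: Nozaki–Hiyama–Kishi macrocyclisation: nickel inserts into the C4–I bond, chromium(III) carries the alkenyl group with retention of the Z geometry and adds only to the aldehyde, closing the ten-membered ring under high dilution; the new C3 centre is of no consequence.

Step 15
Reactants: 25 macrocyclic C3 carbinols
Product: 26 15-O-TBS (1S,10S)-1,10-epoxy-3-oxo-heliangolide 8-methacrylate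
Conditions: Dess–Martin periodinane, NaHCO3, CH2Cl2, 0 °C → rt
Reagents that add atoms: none
Why: Dess–Martin oxidation of the allylic C3 alcohols converges both epimers on the enone.

Step 16
Reactants: 26 15-O-TBS (1S,10S)-1,10-epoxy-3-oxo-heliangolide 8-methacrylate
Product: 27 C1 carbinol (1S,10R) of 15-O-TBS-goyazensolide (3,10-ether, C2=C3 enol ether)
Conditions: Sc(OTf)3 (10 mol%), 2,6-di-tert-butyl-4-methylpyridine (20 mol%), 4 Å MS, CH2Cl2, −40 → 0 °C; product used without delay
Reagents that add atoms: none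
Why: Proposed new method: the Lewis acid binds the epoxide oxygen and loosens the tertiary C10–O bond, the C3 enone oxygen, held behind C10 by the C2–C1 tether, adds anti to the departing oxygen to give a cyclic oxocarbenium ion, and the hindered base removes a C2 proton to leave the C2=C3 enol ether and the C1 carbinol. The closest known reaction types are acid-promoted transannular cyclisations of germacrene 1(10)-epoxides and epoxide opening by a neighbouring carbonyl oxygen to give cyclic ketals or enol ethers. The five-membered oxacycle (O, C3, C2, C1, C10) closes in a formally 5-endo-tet mode, acceptable because the tertiary C10 reacts through a loose, SN1-like transition state. C10 is set by inversion, so its configuration follows from the (10S) epoxide fixed in step 11, while C1 keeps its C–O bond and configuration. The step needs O-attack at C10 to beat hydride shift from C1, β-elimination toward C2, capture by the C8 ester carbonyl and closure by the C4=C5 bond. The last is switched off because that olefin is conjugated to the ketone, the buffered low-temperature conditions disfavour the first two, and the conjugated ketone is the most basic carbonyl and forms the smaller ring.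

Step 17
Reactants: 27 C1 carbinol of 15-O-TBS-goyazensolide
Product: 28 15-O-TBS-goyazensolide
Conditions: Dess–Martin periodinane, NaHCO3, CH2Cl2, 0 °C
Reagents that add atoms: none
Why: Dess–Martin oxidation of the allylic C1 carbinol gives the vinylogous ester of the 3(2H)-furanone and removes the C1 stereocentre; buffering protects the acid-labile enol ether until it is conjugated.

Step 18
Reactants: 28 15-O-TBS-goyazensolide
Product: 29 goyazensolide
Conditions: HF·pyridine, pyridine, THF, 0 °C → rt
Reagents that add atoms: none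
Why: Fluoride cleavage of the primary allylic silyl ether with buffered HF·pyridine, which is non-basic and spares the Michael acceptors and the ester.

**Compound list**

1 | tert-butyl(but-3-yn-1-yloxy)dimethylsilane | C#CCCO[Si](C)(C)C(C)(C)C | starting material
2 | ethylene oxide | C1CO1 | starting material
3 | (E)-[4-(tert-butyldimethylsilyloxy)-2-methylbut-1-enyl]dimethylalane | C[Al](C)/C=C(\C)CCO[Si](C)(C)C(C)(C)C | intermediate (not isolated)
4 | lithium (E)-butyl[4-(tert-butyldimethylsilyloxy)-2-methylbut-1-enyl]dimethylalanate | [Li+].CCCC[Al-](C)(C)/C=C(\C)CCO[Si](C)(C)C(C)(C)C | intermediate (not isolated)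
5 | (E)-6-(tert-butyldimethylsilyloxy)-4-methylhex-3-en-1-ol | OCC/C=C(\C)CCO[Si](C)(C)C(C)(C)C | intermediate
6 | (E)-1-(tert-butyldimethylsilyloxy)-6-(4-methoxybenzyloxy)-3-methylhex-3-ene | COc1ccc(COCC/C=C(\C)CCO[Si](C)(C)C(C)(C)C)cc1 | intermediate
7 | (E)-6-(4-methoxybenzyloxy)-3-methylhex-3-en-1-ol | COc1ccc(COCC/C=C(\C)CCO)cc1 | intermediate
8 | (E)-6-(4-methoxybenzyloxy)-3-methylhex-3-enal | COc1ccc(COCC/C=C(\C)CC=O)cc1 | intermediate
9 | (E)-crotonaldehyde | C/C=C/C=O | starting material
10 | tert-butyldimethyl(prop-2-yn-1-yloxy)silane | C#CCO[Si](C)(C)C(C)(C)C | starting material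
11 | methyl[3-(tert-butyldimethylsilyloxy)prop-1-ynyl]zinc | C[Zn]C#CCO[Si](C)(C)C(C)(C)C | intermediate (not isolated)
12 | (2E,4S)-7-(tert-butyldimethylsilyloxy)hept-2-en-5-yn-4-ol | C/C=C/[C@H](O)C#CCO[Si](C)(C)C(C)(C)C | intermediate
13 | cyclic sodium alkenylaluminate from 12 (five-membered O–Al–C4=C5–C6 ate complex, two 2-methoxyethoxy ligands) | C/C=C/[C@@H]1O[Al-](OCCOC)(OCCOC)C(CO[Si](C)(C)C(C)(C)C)=C1.[Na+] | intermediate (not isolated)
14 | (2Z,4S,5E)-1-(tert-butyldimethylsilyloxy)-2-iodohepta-2,5-dien-4-ol | C/C=C/[C@H](O)/C=C(\I)CO[Si](C)(C)C(C)(C)C | intermediate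
15 | 2-(bromomethyl)acrylic acid | C=C(CBr)C(=O)O | starting material
16 | (2Z,4S,5E)-1-(tert-butyldimethylsilyloxy)-2-iodohepta-2,5-dien-4-yl 2-(bromomethyl)acrylate | C/C=C/[C@H](OC(=O)C(=C)CBr)/C=C(\I)CO[Si](C)(C)C(C)(C)C | intermediate
17 | (S)-3-(bromomethyl)-5-[(Z)-3-(tert-butyldimethylsilyloxy)-2-iodoprop-1-enyl]furan-2(5H)-one | BrCC1=C[C@@H](/C=C(\I)CO[Si](C)(C)C(C)(C)C)OC1=O | intermediate
18 | allylzinc bromide derived from 17 | Br[Zn]CC1=C[C@@H](/C=C(\I)CO[Si](C)(C)C(C)(C)C)OC1=O | intermediate (not isolated)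
19 | (4R,5S)-4-[(1S,3E)-1-hydroxy-6-(4-methoxybenzyloxy)-3-methylhex-3-enyl]-5-[(Z)-3-(tert-butyldimethylsilyloxy)-2-iodoprop-1-enyl]-3-methylenedihydrofuran-2(3H)-one | COc1ccc(COCC/C=C(\C)C[C@H](O)[C@H]2C(=C)C(=O)O[C@@H]2/C=C(\I)CO[Si](C)(C)C(C)(C)C)cc1 | intermediate
20 | C8 methacrylate of 19 | COc1ccc(COCC/C=C(\C)C[C@H](OC(=O)C(C)=C)[C@H]2C(=C)C(=O)O[C@@H]2/C=C(\I)CO[Si](C)(C)C(C)(C)C)cc1 | intermediate
21 | (1S,10S)-1,10-epoxide of 20 | COc1ccc(COCC[C@@H]2O[C@@]2(C)C[C@H](OC(=O)C(C)=C)[C@H]3C(=C)C(=O)O[C@@H]3/C=C(\I)CO[Si](C)(C)C(C)(C)C)cc1 | intermediate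
22 | epoxy primary alcohol (PMB removed from 21) | OCC[C@@H]1O[C@@]1(C)C[C@H](OC(=O)C(C)=C)[C@H]2C(=C)C(=O)O[C@@H]2/C=C(\I)CO[Si](C)(C)C(C)(C)C | intermediate
23 | β,γ-epoxy aldehyde (C3 aldehyde of 22) | O=CC[C@@H]1O[C@@]1(C)C[C@H](OC(=O)C(C)=C)[C@H]2C(=C)C(=O)O[C@@H]2/C=C(\I)CO[Si](C)(C)C(C)(C)C | intermediate
24 | alkenylchromium(III) dichloride derived from 23 | O=CC[C@@H]1O[C@@]1(C)C[C@H](OC(=O)C(C)=C)[C@H]2C(=C)C(=O)O[C@@H]2/C=C(\[Cr](Cl)Cl)CO[Si](C)(C)C(C)(C)C | intermediate (not isolated)
25 | 15-O-TBS (1S,10S)-1,10-epoxy-3-hydroxy-heliangolide 8-methacrylate (C3 epimers) | C=C(C)C(=O)O[C@H]1C[C@]2(C)O[C@H]2CC(O)/C(CO[Si](C)(C)C(C)(C)C)=C\[C@H]2OC(=O)C(=C)[C@H]12 | intermediate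
26 | 15-O-TBS (1S,10S)-1,10-epoxy-3-oxo-heliangolide 8-methacrylate (key-step precursor) | C=C(C)C(=O)O[C@H]1C[C@]2(C)O[C@H]2CC(=O)/C(CO[Si](C)(C)C(C)(C)C)=C\[C@H]2OC(=O)C(=C)[C@H]12 | intermediate
27 | (1S,10R) C1 carbinol of 15-O-TBS-goyazensolide (key-step product) | C=C(C)C(=O)O[C@H]1C[C@@]2(C)OC(=C[C@@H]2O)/C(CO[Si](C)(C)C(C)(C)C)=C\[C@H]2OC(=O)C(=C)[C@H]12 | intermediate
28 | 15-O-TBS-goyazensolide | C=C(C)C(=O)O[C@H]1C[C@@]2(C)OC(=CC2=O)/C(CO[Si](C)(C)C(C)(C)C)=C\[C@H]2OC(=O)C(=C)[C@H]12 | intermediate
29 | goyazensolide | C=C(C)C(=O)O[C@H]1C[C@@]2(C)OC(=CC2=O)/C(CO)=C\[C@H]2OC(=O)C(=C)[C@H]12 | target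

**Step count and risks**

Total: 18 steps. Longest linear sequence: 14 steps (1 → 29 through steps 1–4 and 9–18; the branch 9/10 → 17 → 29 is equally long).

Steps most likely to fail:

1. Step 16 (epoxide opening by the C3 oxygen). The tertiary cation character at C10 may be discharged by migration of the C1 hydride, by β-elimination across C2–C1, or by capture through the C8 ester carbonyl, before the ketone oxygen attacks. The fallback uses known chemistry, sets out from 26 and returns at 28. Dilute aqueous acid (HClO4, THF/H2O, 0 °C) opens the epoxide with water at the tertiary C10 with inversion to give the (1S,10R)-1,10-diol F1. Dess–Martin oxidation of the secondary C1 carbinol gives the 10-hydroxy-1,3-diketone F2. Acid-catalysed cyclodehydration of this α′-hydroxy-1,3-diketone (PPTS, benzene, 40 °C), the classical 3(2H)-furanone synthesis, closes the ring through the C10 hydroxyl with retention at C10 and gives 28.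

2. Step 14 (ring closure on the epoxy aldehyde). The β,γ-epoxy aldehyde may eliminate toward a γ-hydroxy enal, or the chain may oligomerise faster than the ten-membered ring closes. The fallback sets out from 20 and returns at 28; it closes the ring before any oxygen is placed on C1/C10 and therefore gives up the epoxide opening. DDQ frees the olefinic primary alcohol F3, Dess–Martin oxidation gives the robust olefinic aldehyde F4, Nozaki–Hiyama–Kishi closure gives the macrocyclic dienol F5, and oxidation gives the dienone F6. On the closed ring an external oxidant should reach only the outer face of the C1=C10 olefin, which is expected to correspond to the (1R,10R) series, so the C10 oxygen is introduced with retention. Upjohn dihydroxylation (OsO4, NMO) of the only electron-rich olefin gives the (1R,10R)-1,10-diol F7; Dess–Martin oxidation then gives the hydroxy-diketone F2, which is cyclodehydrated to 28 as above.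

3. Step 11 (asymmetric epoxidation of 20). The basic aqueous medium may attack the α-methylene lactone or the methacrylate, or facial selectivity may be poor on this polyfunctional chain. The fallback sets out from 6 and returns at 21; it moves the epoxidation to the simple bis-ether, where no base-sensitive group is present. The same ent-Shi conditions give the (S,S)-epoxide F8, TBAF gives the epoxy alcohol F9, and buffered Dess–Martin oxidation gives the β,γ-epoxy aldehyde F10, used at once. Zinc Barbier reaction with 17 gives the epoxy adduct F11, and methacrylation as in step 10 gives 21.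

**Further compounds**

F1 | step 16 | (1S,10R)-1,10-dihydroxy-3-oxo-heliangolide 8-methacrylate 15-TBS ether | C=C(C)C(=O)O[C@H]1C[C@@](C)(O)[C@@H](O)CC(=O)/C(CO[Si](C)(C)C(C)(C)C)=C\[C@H]2OC(=O)C(=C)[C@H]12
F2 | step 16 | (10R)-10-hydroxy-1,3-dioxo-heliangolide 8-methacrylate 15-TBS ether | C=C(C)C(=O)O[C@H]1C[C@@](C)(O)C(=O)CC(=O)/C(CO[Si](C)(C)C(C)(C)C)=C\[C@H]2OC(=O)C(=C)[C@H]12
F3 | step 14 | olefinic primary alcohol (PMB removed from 20) | OCC/C=C(\C)C[C@H](OC(=O)C(C)=C)[C@H]1C(=C)C(=O)O[C@@H]1/C=C(\I)CO[Si](C)(C)C(C)(C)C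
F4 | step 14 | olefinic aldehyde (C3 aldehyde of F3) | O=CC/C=C(\C)C[C@H](OC(=O)C(C)=C)[C@H]1C(=C)C(=O)O[C@@H]1/C=C(\I)CO[Si](C)(C)C(C)(C)C
F5 | step 14 | 15-O-TBS 3-hydroxy-heliangolide 8-methacrylate with 1(10)E olefin (C3 epimers) | C=C(C)C(=O)O[C@H]1C/C(C)=C/CC(O)/C(CO[Si](C)(C)C(C)(C)C)=C\[C@H]2OC(=O)C(=C)[C@H]12
F6 | step 14 | 15-O-TBS 3-oxo-heliangolide 8-methacrylate with 1(10)E olefin | C=C(C)C(=O)O[C@H]1C/C(C)=C/CC(=O)/C(CO[Si](C)(C)C(C)(C)C)=C\[C@H]2OC(=O)C(=C)[C@H]12
F7 | step 14 | (1R,10R)-1,10-dihydroxy-3-oxo-heliangolide 8-methacrylate 15-TBS ether | C=C(C)C(=O)O[C@H]1C[C@@](C)(O)[C@H](O)CC(=O)/C(CO[Si](C)(C)C(C)(C)C)=C\[C@H]2OC(=O)C(=C)[C@H]12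
F8 | step 11 | (2S,3S)-2-[2-(tert-butyldimethylsilyloxy)ethyl]-3-[2-(4-methoxybenzyloxy)ethyl]-2-methyloxirane | COc1ccc(COCC[C@@H]2O[C@@]2(C)CCO[Si](C)(C)C(C)(C)C)cc1
F9 | step 11 | 2-{(2S,3S)-3-[2-(4-methoxybenzyloxy)ethyl]-2-methyloxiran-2-yl}ethanol | COc1ccc(COCC[C@@H]2O[C@@]2(C)CCO)cc1
F10 | step 11 | 2-{(2S,3S)-3-[2-(4-methoxybenzyloxy)ethyl]-2-methyloxiran-2-yl}acetaldehyde | COc1ccc(COCC[C@@H]2O[C@@]2(C)CC=O)cc1
F11 | step 11 | (1S,10S)-epoxy Barbier adduct (C8 hydroxyl free; desmethacryloyl 21) | COc1ccc(COCC[C@@H]2O[C@@]2(C)C[C@H](O)[C@H]3C(=C)C(=O)O[C@@H]3/C=C(\I)CO[Si](C)(C)C(C)(C)C)cc1
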